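The oxocene is assembled by a convergent oxa-[6+2] annulation (atoms numbered along the C15 chain). It exploits two features of the eight-membered ring: the 1,3-dioxygen pattern O1–C7–C8–C9–O (an aldol retron) and the allylic ether O1–C13 next to the cis C11=C12 bond (a Nicholas retron, the alkene being carried as its Co2(CO)6–alkyne complex). A silyl enol ether (C8=C9) bearing a cobalt-complexed propargylic methyl ether (C13) meets an α-silyloxy aldehyde (C7) under BF3·OEt2. Mukaiyama aldol addition forges C7–C8, then the aldolate oxygen captures the propargylic cation to forge O1–C13, closing the ring in one operation.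

Key step: step 11

Remark on numbering: C1≡C2–C3=C4–C5–C6(Cl)–C7(O1)–C8–C9(OAc)–C10(OAc)–C11=C12–C13(O1)–C14–C15.
Assumption: the methoxy-bearing carbon (future C13) of 2, 4–8 and 14 is carried as a mixture of epimers, because it is planarised in step 11; the SMILES leave this centre undefined.
Assumption: in step 2 the ProPhenol enantiomer is the one that gives the 3S carbinol (to be confirmed on a model aldehyde).

Step 1
Reactants: 1 pent-1-yn-3-ol (racemic)
Product: 2 3-methoxypent-1-yne (racemic)
Conditions: NaH (1.0 equiv), MeI, THF, 0 °C to rt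
Reagents that add atoms: iodomethane, CI
Why: Williamson etherification of the sodium alkoxide should install the methoxy group, which is the later Nicholas leaving group and survives the basic steps.

Step 2
Reactants: 2 3-methoxypent-1-yne; 3 methacrolein
Product: 4 (3S)-6-methoxy-2-methyloct-1-en-4-yn-3-ol (epimers at C6)
Conditions: Me2Zn (3 equiv), ProPhenol ligand (10 mol %, enantiomer giving the 3S alcohol), Ph3PO (20 mol %), toluene, 0 °C
Reagents that add atoms: none
Why: Zinc–ProPhenol-catalysed asymmetric alkynylation of the enal should set the future C10 centre by catalyst control of the carbonyl face, the remote methoxy centre remaining an irrelevant epimer mixture.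

Step 3
Reactants: 4 (3S)-6-methoxy-2-methyloct-1-en-4-yn-3-ol
Product: 5 tert-butyl{[(3S)-6-methoxy-2-methyloct-1-en-4-yn-3-yl]oxy}dimethylsilane
Conditions: TBSCl, imidazole, DMF, rt
Reagents that add atoms: tert-butyldimethylsilyl chloride, CC(C)(C)[Si](C)(C)Cl
Why: Standard silylation should block the C10 oxygen as a bulky ether that neither ionises nor acts as a nucleophile in the key step.

Step 4
Reactants: 5 tert-butyl{[(3S)-6-methoxy-2-methyloct-1-en-4-yn-3-yl]oxy}dimethylsilane
Product: 6 (3R)-3-(tert-butyldimethylsilyloxy)-6-methoxyoct-4-yn-2-one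
Conditions: OsO4 (2 mol %), NaIO4 (4 equiv), 2,6-lutidine, dioxane/H2O 3:1, rt
Reagents that add atoms: osmium tetroxide, O=[Os](=O)(=O)=O (oxygen carrier); sodium periodate, [Na+].[O-]I(=O)(=O)=O (terminal oxygen source)
Why: Lemieux–Johnson cleavage of the 1,1-disubstituted alkene, which is dihydroxylated far faster than the internal alkyne, should unmask the methyl ketone without touching the C10 centre.

Step 5
Reactants: 6 (3R)-3-(tert-butyldimethylsilyloxy)-6-methoxyoct-4-yn-2-one
Product: 7 (3R)-3-(tert-butyldimethylsilyloxy)-6-methoxy-2-(trimethylsilyloxy)oct-1-en-4-yne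
Conditions: LiN(SiMe3)2, Me3SiCl (in situ quench), THF, −78 °C; pentane, filtration
Reagents that add atoms: chlorotrimethylsilane, C[Si](C)(C)Cl
Why: Kinetic deprotonation of the methyl group by the bulky amide with in situ silyl trapping should give the less substituted enol silane (the C8 nucleophile), the hindered α-silyloxy C10–H being left alone.

Step 6
Reactants: 7 (3R)-3-(tert-butyldimethylsilyloxy)-6-methoxy-2-(trimethylsilyloxy)oct-1-en-4-yne
Product: 8 hexacarbonyldicobalt complex of 7 (Co2(CO)6 bridging the C4≡C5 alkyne; configuration at C3 unchanged)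
Conditions: Co2(CO)8 (1.05 equiv), pentane, rt; filtration through neutral alumina
Reagents that add atoms: dicobalt octacarbonyl, O=C=[Co](=C=O)(=C=O)(=C=O)[Co](=C=O)(=C=O)(=C=O)=C=O
Why: Alkyne complexation under neutral conditions with loss of two CO should leave the enol silane intact and install the bent, cation-stabilising Co2(CO)6 unit.

Step 7
Reactants: 9 L-allylglycine, (2S)-2-aminopent-4-enoic acid
Product: 10 (2S)-2-hydroxypent-4-enoic acid
Conditions: NaNO2, 1 M H2SO4 (aq), 0 °C to rt
Reagents that add atoms: water, O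
Why: Diazotisation with carboxylate participation (α-lactone, double inversion) should give the α-hydroxy acid with net retention, fixing the future C6 as S.

Step 8
Reactants: 10 (2S)-2-hydroxypent-4-enoic acid
Product: 11 methyl (2S)-2-hydroxypent-4-enoate
Conditions: MeOH, cat. H2SO4, reflux
Reagents that add atoms: methanol, CO
Why: Fischer esterification should proceed without affecting the stereocentre.

Step 9
Reactants: 11 methyl (2S)-2-hydroxypent-4-enoate
Product: 12 methyl (2S)-2-(tert-butyldiphenylsilyloxy)pent-4-enoate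
Conditions: TBDPSCl, imidazole, DMF, rt
Reagents that add atoms: tert-butyldiphenylsilyl chloride, CC(C)(C)[Si](Cl)(c1ccccc1)c1ccccc1
Why: Silylation should give a non-chelating, hindered ether that survives BF3·OEt2 and buffered HF and favours Felkin-type addition later.

Step 10
Reactants: 12 methyl (2S)-2-(tert-butyldiphenylsilyloxy)pent-4-enoate
Product: 13 (2S)-2-(tert-butyldiphenylsilyloxy)pent-4-enal
Conditions: i-Bu2AlH (1.1 equiv), CH2Cl2, −78 °C; aqueous sodium potassium tartrate
Reagents that add atoms: none
Why: Low-temperature i-Bu2AlH reduction should stop at the tetrahedral aluminium hemiacetal and release the aldehyde on work-up without epimerisation.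

Step 11
Reactants: 13 (2S)-2-(tert-butyldiphenylsilyloxy)pent-4-enal; 8 hexacarbonyldicobalt complex of the enol silane
Product: 15 cobalt-complexed oxocanone (ring O1–C7–C8–C9(=O)–C10(OTBS)–C11≡C12–C13(Et), alkyne bound to Co2(CO)6, C7 bearing the (1S)-1-(TBDPS-oxy)but-3-enyl group, 7R, 7,13-cis), via difluoroboron aldolate 14 (not isolated)
Conditions: 13 precomplexed with BF3·OEt2 (1.2 equiv), CH2Cl2 (0.02 M), −78 °C, slow addition of 8; then BF3·OEt2 (1.5 equiv), −78 to 0 °C; aq. NaHCO3
Reagents that add atoms: none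
Why: Proposed new method: at −78 °C the BF3-activated aldehyde 13 should be attacked by C8 of enol silane 8 (Mukaiyama aldol, C7–C8) to give aldolate 14, and on warming BF3 should ionise the C13 methyl ether to the Co2(CO)6-stabilised propargylic cation, which the C7 oxygen captures (Nicholas etherification, O1–C13). The closest known reaction types are the Mukaiyama aldol addition, the intramolecular Nicholas etherification used for medium-ring ethers, and cobalt-mediated formal [5+2] and [6+2] annulations of enol silanes with reagents that combine a Nicholas cation precursor and a π-nucleophile; new is their merger with a C=O as the two-atom partner. The eight-membered ring closes by O-attack on the cationic carbon in the endo mode with respect to the complexed alkyne (C11 and C12 inside the ring), which the roughly 140° bend of the complexed alkyne should favour. C7 is set by polar Felkin–Anh (Cornforth) addition anti to the non-chelating C6 silyloxy group (6,7-anti, 7R). C13 is set under thermodynamic control, because the planar cation can re-form from the cyclic ether under BF3, in favour of the 7,13-cis isomer (13R). The step needs the aldol to precede ionisation (precomplexed aldehyde, low temperature) and O7 to be the only competent nucleophile, which is secured because the C10 silyl ether is deactivated toward ionisation by the adjacent C9 ketone, the TBDPS ether is hindered, and rings smaller than eight cannot hold the bent alkyne complex.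

Step 12
Reactants: 15 cobalt-complexed oxocanone
Product: 16 cobalt-complexed C10-hydroxy oxocanone
Conditions: HF·pyridine, pyridine, THF, 0 °C
Reagents that add atoms: none
Why: Buffered HF should cleave the TBS ether next to the ketone much faster than the hindered secondary TBDPS ether.

Step 13
Reactants: 16 cobalt-complexed C10-hydroxy oxocanone
Product: 17 cobalt-complexed 9,10-trans-diol (9R,10S)
Conditions: Me4NBH(OAc)3, MeCN/AcOH 1:1, −30 to −20 °C
Reagents that add atoms: none
Why: Hydroxyl-directed (Saksena–Evans type) reduction should bind boron at the C10 hydroxyl and deliver hydride to C9 on the same face, placing the new C9 hydroxyl trans to the C10 hydroxyl.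

Step 14
Reactants: 17 cobalt-complexed 9,10-trans-diol
Product: 18 cobalt-complexed 9,10-diacetate
Conditions: Ac2O, pyridine, DMAP (cat.), CH2Cl2, rt
Reagents that add atoms: acetic anhydride, CC(=O)OC(C)=O
Why: Standard acylation of both secondary alcohols under non-acidic conditions should not ionise the propargylic positions of the complex.

Step 15
Reactants: 18 cobalt-complexed 9,10-diacetate
Product: 19 (2R,4R,5R,8R)-2-[(1S)-1-(tert-butyldiphenylsilyloxy)but-3-enyl]-8-ethyl-3,4,5,8-tetrahydro-2H-oxocine-4,5-diyl diacetate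
Conditions: n-Bu3SnH (5 equiv), benzene, 65 °C
Reagents that add atoms: none
Why: Reductive decomplexation of the endocyclic dicobalt–alkyne complex with tin hydride should deliver both hydrogens to the same side and give the ring cis C11=C12 alkene, the only geometry the eight-membered ring allows.

Step 16
Reactants: 19 silyl-protected oxocene diacetate
Product: 20 (2R,4R,5R,8R)-8-ethyl-2-[(1S)-1-hydroxybut-3-enyl]-3,4,5,8-tetrahydro-2H-oxocine-4,5-diyl diacetate
Conditions: n-Bu4NF, AcOH (1:1), THF, rt
Reagents that add atoms: none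
Why: Acetic acid-buffered fluoride should remove the TBDPS group while suppressing acetate cleavage or migration.

Step 17
Reactants: 20 C6 alcohol
Product: 21 (2R,4R,5R,8R)-2-[(1R)-1-chlorobut-3-enyl]-8-ethyl-3,4,5,8-tetrahydro-2H-oxocine-4,5-diyl diacetate
Conditions: CCl4, (n-C8H17)3P, toluene, 80 °C
Reagents that add atoms: carbon tetrachloride, ClC(Cl)(Cl)Cl
Why: Appel-type chlorination via the alkoxyphosphonium salt and SN2 attack of chloride should invert C6 (6S to 6R) and convert the 6,7-anti oxygen pattern into the 6,7-syn chlorohydrin ether.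

Step 18
Reactants: 22 vinyl bromide; 23 (triisopropylsilyl)acetylene
Product: 24 (but-3-en-1-yn-1-yl)triisopropylsilane
Conditions: Pd(PPh3)4 (2 mol %), CuI (4 mol %), i-Pr2NH, THF, 0 °C to rt
Reagents that add atoms: none
Why: Sonogashira coupling of the vinyl halide with the terminal alkyne should give the silyl-capped conjugated enyne.

Step 19
Reactants: 21 chloro oxocene diacetate; 24 (but-3-en-1-yn-1-yl)triisopropylsilane
Product: 25 (2R,4R,5R,8R)-2-[(1R,3Z)-1-chloro-6-(triisopropylsilyl)hex-3-en-5-ynyl]-8-ethyl-3,4,5,8-tetrahydro-2H-oxocine-4,5-diyl diacetate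
Conditions: 24 (4 equiv), second-generation Grubbs catalyst (H2IMes)(PCy3)Cl2Ru=CHPh (10 mol %), CH2Cl2, 40 °C
Reagents that add atoms: none
Why: Cross-metathesis of a terminal alkene with a conjugated enyne is kinetically Z-selective (small alkynyl group in the metallacyclobutane), and the hindered ring alkene flanked by the allylic acetate and ether carbons should not be engaged.

Step 20
Reactants: 25 silyl-capped Z-enyne
Product: 26 target, (2R,4R,5R,8R)-2-[(1R,3Z)-1-chlorohex-3-en-5-ynyl]-8-ethyl-3,4,5,8-tetrahydro-2H-oxocine-4,5-diyl diacetate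
Conditions: n-Bu4NF, AcOH (1:1), THF, 0 °C
Reagents that add atoms: none
Why: Fluoride cleavage of the alkynyl–silicon bond is fast at 0 °C and, when buffered, should spare the acetates and the secondary chloride.

Compound list
1 | pent-1-yn-3-ol (racemic) | CCC(O)C#C | starting material
2 | 3-methoxypent-1-yne (racemic) | CCC(OC)C#C | intermediate
3 | methacrolein (2-methylprop-2-enal) | CC(=C)C=O | starting material
4 | (3S)-6-methoxy-2-methyloct-1-en-4-yn-3-ol (epimers at C6) | C=C(C)[C@H](O)C#CC(OC)CC | intermediate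
5 | tert-butyl{[(3S)-6-methoxy-2-methyloct-1-en-4-yn-3-yl]oxy}dimethylsilane | C=C(C)[C@H](O[Si](C)(C)C(C)(C)C)C#CC(OC)CC | intermediate
6 | (3R)-3-(tert-butyldimethylsilyloxy)-6-methoxyoct-4-yn-2-one | CC(=O)[C@H](O[Si](C)(C)C(C)(C)C)C#CC(OC)CC | intermediate
7 | (3R)-3-(tert-butyldimethylsilyloxy)-6-methoxy-2-(trimethylsilyloxy)oct-1-en-4-yne | C=C(O[Si](C)(C)C)[C@H](O[Si](C)(C)C(C)(C)C)C#CC(OC)CC | intermediate
8 | hexacarbonyldicobalt complex of 7 (Co2(CO)6 on the C4≡C5 alkyne) | C=C(O[Si](C)(C)C)[C@H](O[Si](C)(C)C(C)(C)C)C12C3(C(OC)CC)[Co]1(=C=O)(=C=O)(=C=O)[Co]23(=C=O)(=C=O)=C=O | intermediate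
9 | L-allylglycine, (2S)-2-aminopent-4-enoic acid | C=CC[C@H](N)C(=O)O | starting material
10 | (2S)-2-hydroxypent-4-enoic acid | C=CC[C@H](O)C(=O)O | intermediate
11 | methyl (2S)-2-hydroxypent-4-enoate | C=CC[C@H](O)C(=O)OC | intermediate
12 | methyl (2S)-2-(tert-butyldiphenylsilyloxy)pent-4-enoate | C=CC[C@H](O[Si](c1ccccc1)(c1ccccc1)C(C)(C)C)C(=O)OC | intermediate
13 | (2S)-2-(tert-butyldiphenylsilyloxy)pent-4-enal | C=CC[C@H](O[Si](c1ccccc1)(c1ccccc1)C(C)(C)C)C=O | intermediate
14 | difluoroboron aldolate: open-chain (6S,7R) aldol adduct of 13 and 8, C7–O–BF2, C9 ketone, cobalt complex retained (not isolated) | C=CC[C@H](O[Si](c1ccccc1)(c1ccccc1)C(C)(C)C)[C@H](OB(F)F)CC(=O)[C@H](O[Si](C)(C)C(C)(C)C)C12C3(C(OC)CC)[Co]1(=C=O)(=C=O)(=C=O)[Co]23(=C=O)(=C=O)=C=O | intermediate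
15 | cobalt-complexed oxocanone: ring O1–C7–C8–C9(=O)–C10(OTBS)–C11≡C12[Co2(CO)6]–C13(Et), C7 bearing (1S)-1-(TBDPS-oxy)but-3-enyl, 7,13-cis | C=CC[C@H](O[Si](c1ccccc1)(c1ccccc1)C(C)(C)C)[C@H]1CC(=O)[C@H](O[Si](C)(C)C(C)(C)C)C23C4([C@@H](CC)O1)[Co]2(=C=O)(=C=O)(=C=O)[Co]34(=C=O)(=C=O)=C=O | intermediate
16 | cobalt-complexed C10-hydroxy oxocanone (TBS removed from 15) | C=CC[C@H](O[Si](c1ccccc1)(c1ccccc1)C(C)(C)C)[C@H]1CC(=O)[C@H](O)C23C4([C@@H](CC)O1)[Co]2(=C=O)(=C=O)(=C=O)[Co]34(=C=O)(=C=O)=C=O | intermediate
17 | cobalt-complexed 9,10-trans-diol (9R,10S) | C=CC[C@H](O[Si](c1ccccc1)(c1ccccc1)C(C)(C)C)[C@H]1C[C@@H](O)[C@H](O)C23C4([C@@H](CC)O1)[Co]2(=C=O)(=C=O)(=C=O)[Co]34(=C=O)(=C=O)=C=O | intermediate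
18 | cobalt-complexed 9,10-diacetate | C=CC[C@H](O[Si](c1ccccc1)(c1ccccc1)C(C)(C)C)[C@H]1C[C@@H](OC(C)=O)[C@H](OC(C)=O)C23C4([C@@H](CC)O1)[Co]2(=C=O)(=C=O)(=C=O)[Co]34(=C=O)(=C=O)=C=O | intermediate
19 | (2R,4R,5R,8R)-2-[(1S)-1-(tert-butyldiphenylsilyloxy)but-3-enyl]-8-ethyl-3,4,5,8-tetrahydro-2H-oxocine-4,5-diyl diacetate | C=CC[C@H](O[Si](c1ccccc1)(c1ccccc1)C(C)(C)C)[C@H]1C[C@@H](OC(C)=O)[C@H](OC(C)=O)/C=C\[C@@H](CC)O1 | intermediate
20 | (2R,4R,5R,8R)-8-ethyl-2-[(1S)-1-hydroxybut-3-enyl]-3,4,5,8-tetrahydro-2H-oxocine-4,5-diyl diacetate | C=CC[C@H](O)[C@H]1C[C@@H](OC(C)=O)[C@H](OC(C)=O)/C=C\[C@@H](CC)O1 | intermediate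
21 | (2R,4R,5R,8R)-2-[(1R)-1-chlorobut-3-enyl]-8-ethyl-3,4,5,8-tetrahydro-2H-oxocine-4,5-diyl diacetate | C=CC[C@@H](Cl)[C@H]1C[C@@H](OC(C)=O)[C@H](OC(C)=O)/C=C\[C@@H](CC)O1 | intermediate
22 | vinyl bromide | C=CBr | starting material
23 | (triisopropylsilyl)acetylene | C#C[Si](C(C)C)(C(C)C)C(C)C | starting material
24 | (but-3-en-1-yn-1-yl)triisopropylsilane | C=CC#C[Si](C(C)C)(C(C)C)C(C)C | intermediate
25 | (2R,4R,5R,8R)-2-[(1R,3Z)-1-chloro-6-(triisopropylsilyl)hex-3-en-5-ynyl]-8-ethyl-3,4,5,8-tetrahydro-2H-oxocine-4,5-diyl diacetate | CC(C)[Si](C(C)C)(C(C)C)C#C/C=C\C[C@@H](Cl)[C@H]1C[C@@H](OC(C)=O)[C@H](OC(C)=O)/C=C\[C@@H](CC)O1 | intermediate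
26 | (2R,4R,5R,8R)-2-[(1R,3Z)-1-chlorohex-3-en-5-ynyl]-8-ethyl-3,4,5,8-tetrahydro-2H-oxocine-4,5-diyl diacetate | C#C/C=C\C[C@@H](Cl)[C@H]1C[C@@H](OC(C)=O)[C@H](OC(C)=O)/C=C\[C@@H](CC)O1 | target

Total step count: 20. Longest linear sequence: 15 steps (steps 1–6, 11–17, 19 and 20).

Steps most likely to fail

Step 11 (proposed new method). The propargylic methyl ether may ionise before the aldol addition, leading to elimination or oligomerisation. Capture of the cation by the boron-bound aldolate oxygen may be sluggish, retro-aldol cleavage may occur on warming, or equilibration to the 7,13-cis ether may be incomplete. The fallback uses two separate known reactions. From 13 and 8, a Mukaiyama aldol addition alone (BF3·OEt2, 1.1 equiv, CH2Cl2, −78 °C, quenched cold with aqueous NaHCO3) should give the isolated (6S,7R)-β-hydroxy ketone complex F1. A separate intramolecular Nicholas etherification of the free alcohol (BF3·OEt2, CH2Cl2, 0.005 M, −20 to 0 °C, equilibrating) should then close the ring and return to 15.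

Step 17. The alkoxyphosphonium intermediate may undergo elimination toward the 1,3-diene, or the ring oxygen may participate, giving retention or ring contraction. The fallback replaces phosphonium activation by sulfonate displacement. From 20, chloromethanesulfonyl chloride (2,6-lutidine, CH2Cl2, 0 °C) should give the chloromethanesulfonate F2. Its SN2 displacement with LiCl in DMF at room temperature should proceed with inversion and return to 21.

Step 19. Z selectivity may erode, 21 may homodimerise, or the oxocene may undergo ring-opening metathesis. The fallback avoids metathesis. From 21, chemoselective Lemieux–Johnson cleavage of the monosubstituted alkene (OsO4 cat., NaIO4, 2,6-lutidine, dioxane/H2O) should give the β-chloro aldehyde F3. Z-selective Peterson olefination with lithiated 1,3-bis(triisopropylsilyl)propyne (n-BuLi, THF, −78 °C) should then return to 25.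

Further compounds
F1 | step 11 | (6S,7R)-β-hydroxy ketone complex (open-chain aldol adduct of 13 and 8 with free C7 hydroxyl) | C=CC[C@H](O[Si](c1ccccc1)(c1ccccc1)C(C)(C)C)[C@H](O)CC(=O)[C@H](O[Si](C)(C)C(C)(C)C)C12C3(C(OC)CC)[Co]1(=C=O)(=C=O)(=C=O)[Co]23(=C=O)(=C=O)=C=O
F2 | step 17 | (2R,4R,5R,8R)-2-{(1S)-1-[(chloromethanesulfonyl)oxy]but-3-enyl}-8-ethyl-3,4,5,8-tetrahydro-2H-oxocine-4,5-diyl diacetate | C=CC[C@H](OS(=O)(=O)CCl)[C@H]1C[C@@H](OC(C)=O)[C@H](OC(C)=O)/C=C\[C@@H](CC)O1
F3 | step 19 | (3R)-3-chloro-3-[(2R,4R,5R,8R)-4,5-diacetoxy-8-ethyl-3,4,5,8-tetrahydro-2H-oxocin-2-yl]propanal | O=CC[C@@H](Cl)[C@H]1C[C@@H](OC(C)=O)[C@H](OC(C)=O)/C=C\[C@@H](CC)O1
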